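Ring B (C5–C10, eremophilane numbering) is cut into two three-carbon halves, C5–C6–C7 and C8–C9–C10. The C8 carbonyl makes C10 a radical acceptor and C8 an electrophile. C5 is reached as a tertiary radical by hydrogen atom transfer to a C5=C14 methylene group, which also creates the angular methyl group. C7 is the γ-carbon of an allylboronate whose transposition leaves the isopropenyl group. One operation turns an acyclic enal (C3 and C4 set beforehand) into the trans-decalin: 6-exo radical conjugate addition closes ring A, and the unveiled aldehyde is then allylborated to close ring B. Oxidation, Rubottom hydroxylation at C9 and acylation finish the route.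

Key step: step 8

Assumption: compounds 1, 2, 4, 8, 11 and 21 are taken as commercial. Ring A = C1–C5, C10; ring B = C5–C10; C14 is on C5, C15 on C4, C11–C13 form the isopropenyl group. α/β refer to the drawing in which C14 and C15 are β.

Step 1
Reactants: 1 pent-4-enal; 2 (E)-but-2-enal
Product: 3 (E)-hex-2-enedial
Conditions: second-generation Hoveyda–Grubbs catalyst (cat.), CH2Cl2, 40 °C
Reagents that add atoms: none
Why: Olefin cross-metathesis of a terminal alkene with an electron-poor partner should give the E-enal and leave both formyl groups untouched.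

Step 2
Reactants: 4 but-3-yn-2-ol (the single enantiomer that leads to 7 in step 4)
Product: 5 but-3-yn-2-yl methanesulfonate
Conditions: MsCl, Et3N, CH2Cl2, −78 to 0 °C
Reagents that add atoms: methanesulfonyl chloride CS(=O)(=O)Cl
Why: O-sulfonylation does not touch the C–O bond, so the configuration is kept.

Step 3
Reactants: 5 but-3-yn-2-yl methanesulfonate
Product: 6 tributyl(buta-1,2-dien-1-yl)stannane
Conditions: Bu3SnH, LDA, THF, 0 °C; CuBr·SMe2, −78 °C; then 5
Reagents that add atoms: tributylstannane CCCC[SnH](CCCC)CCCC
Why: Anti SN2′ displacement of the propargylic mesylate by a stannylcopper reagent should carry the point chirality into the axial chirality of the allene.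

Step 4
Reactants: 3 (E)-hex-2-enedial; 6 tributyl(buta-1,2-dien-1-yl)stannane (one enantiomer, of the sense that gives the drawn configuration of 7)
Product: 7 (2E,6R,7R)-6-hydroxy-7-methylnon-2-en-8-ynal
Conditions: BF3·OEt2, CH2Cl2, −78 °C
Reagents that add atoms: none
Why: Lewis acid promoted SE2′ propargylation by the allenylstannane should take the more electrophilic saturated aldehyde; attack anti to tin sets C4 from the allene axis, and the open antiperiplanar transition state gives the syn relation that sets C3.

Step 5
Reactants: 7 (2E,6R,7R)-6-hydroxy-7-methylnon-2-en-8-ynal; 8 angelic acid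
Product: 10 (2E,6R,7R)-6-angeloyloxy-7-methylnon-2-en-8-ynal, via mixed anhydride 9 (not isolated)
Conditions: 8, 2,4,6-trichlorobenzoyl chloride, Et3N, toluene, rt; then 7, 80 °C
Reagents that add atoms: none
Why: Yamaguchi esterification without a nucleophilic catalyst acylates C3–OH with retention and should avoid Z to E isomerisation of the angelate.

Step 6
Reactants: 10 (2E,6R,7R)-6-angeloyloxy-7-methylnon-2-en-8-ynal; 11 2-methylbut-3-en-1-ol
Product: 12 (2E,6R,7R,10E)-6-angeloyloxy-12-hydroxy-7,11-dimethyl-8-methylidenedodeca-2,10-dienal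
Conditions: [CpRu(MeCN)3]PF6 (cat.), acetone, rt
Reagents that add atoms: none
Why: The ruthenium-catalysed intermolecular Alder-ene coupling joins the internal alkyne carbon (C5) to the terminal alkene carbon (C6) through a ruthenacyclopentene. β-Hydride elimination of the tertiary allylic hydrogen gives the skipped diene; the stereocentre of 11 is lost, and the C7=C11 geometry does not matter later.

Step 7
Reactants: 12 (2E,6R,7R,10E)-6-angeloyloxy-12-hydroxy-7,11-dimethyl-8-methylidenedodeca-2,10-dienal
Product: 13 (2E,6R,7R,10E)-6-angeloyloxy-7,11-dimethyl-8-methylidene-12-(pinacolatoboryl)dodeca-2,10-dienal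
Conditions: B2pin2, Pd(MeCN)4(BF4)2 (cat.), DMSO–MeOH, rt
Reagents that add atoms: bis(pinacolato)diboron CC1(C)OB(OC1(C)C)B1OC(C)(C)C(C)(C)O1
Why: Palladium-catalysed borylation of the allylic alcohol through an η3-allylpalladium species should deliver boron to the less hindered primary terminus (C12) and touch no stereocentre.

Step 8
Reactants: 13 (2E,6R,7R,10E)-6-angeloyloxy-7,11-dimethyl-8-methylidene-12-(pinacolatoboryl)dodeca-2,10-dienal
Product: 16 3α-angeloyloxy-8β-hydroxy-10αH-eremophil-11-ene, via monocyclic aldehyde 14 (not isolated), via pinacol borate 15 (not isolated)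
Conditions: Fe(acac)3 (cat.), PhSiH3, EtOH–THF (0.01 M), rt then 50 °C; aq. NH4Cl
Reagents that add atoms: none
Why: Proposed new method: an iron hydride formed from Fe(acac)3 and PhSiH3 transfers a hydrogen atom to C14 of the 1,1-disubstituted alkene, the tertiary C5 radical adds 6-exo-trig to C10 of the enal (ring A), and reduction and protonation of the α-formyl radical unveil saturated aldehyde 14, whose C8 carbonyl is then attacked by the γ-carbon C7 of the allylboronate through a closed six-membered boron chair (6-exo closure of ring B) with transposition to the isopropenyl group. The closest known reaction types are the reductive olefin coupling by metal-hydride hydrogen atom transfer (Giese-type cyclisation) and the uncatalysed intramolecular allylboration of aldehydes, and only their union in one flask is new. C10 is set by a chair transition state with C3–O, C4–CH3 and the enal arm equatorial, and C5 by the same chair, in which the long C6 arm takes the equatorial-like site anti to C3 and the methyl group the axial-like site. C7 and C8 are set by the trans-decalin-like bicyclic Zimmerman–Traxler chair, which places isopropenyl and O–B equatorial. The step needs hydrogen atom transfer to the 1,1-disubstituted alkene rather than to the trisubstituted allylboronate, the angelate or the enal, which the higher rate for less substituted electron-neutral alkenes should secure. It also needs the boronate to wait, which the conjugated and remote enal carbonyl (ten-membered transition state), high dilution and the late warming should secure.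

Step 9
Reactants: 16 3α-angeloyloxy-8β-hydroxy-10αH-eremophil-11-ene
Product: 17 3α-angeloyloxy-10αH-eremophil-11-en-8-one
Conditions: Dess–Martin periodinane, CH2Cl2, 0 °C to rt
Reagents that add atoms: none
Why: Dess–Martin oxidation works without base, so the equatorial C7 centre and the unconjugated isopropenyl group should survive.

Step 10
Reactants: 17 3α-angeloyloxy-10αH-eremophil-11-en-8-one
Product: 18 3α-angeloyloxy-8-trimethylsilyloxy-10αH-eremophila-8,11-diene
Conditions: LiHMDS, TMSCl (internal quench), THF, −78 °C
Reagents that add atoms: chlorotrimethylsilane C[Si](C)(C)Cl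
Why: Kinetic enolisation with in situ silylation should remove a proton of the less hindered C9 methylene group rather than the tertiary C7–H, and at −78 °C it should leave the angelate alone.

Step 11
Reactants: 18 3α-angeloyloxy-8-trimethylsilyloxy-10αH-eremophila-8,11-diene
Product: 20 3α-angeloyloxy-9α-hydroxy-10αH-eremophil-11-en-8-one, via silyloxy ketone 19 (not isolated)
Conditions: mCPBA, CH2Cl2, −20 °C; then citric acid (cat.), THF–H2O
Reagents that add atoms: 3-chloroperoxybenzoic acid O=C(OO)c1cccc(Cl)c1
Why: In the Rubottom oxidation the peracid takes the electron-rich silyl enol ether before any other alkene, from the α face opposite the axial C14 methyl group, which sets the equatorial 9α oxygen.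

Step 12
Reactants: 20 3α-angeloyloxy-9α-hydroxy-10αH-eremophil-11-en-8-one; 21 (E)-3-methylpent-2-enoic acid
Product: 23 target, (3R,4R,5R,7S,9S,10R)-3α-angeloyloxy-9α-[(E)-3-methylpent-2-enoyloxy]eremophil-11-en-8-one, via O-acylisourea 22 (not isolated)
Conditions: DCC, DMAP (cat.), CH2Cl2, 0 °C
Reagents that add atoms: none
Why: Steglich esterification acylates the C9 oxygen with retention, and the all-equatorial C7 and C9 centres are also the thermodynamic ones.

Compound list
1 | pent-4-enal | C=CCCC=O | starting material
2 | (E)-but-2-enal | C/C=C/C=O | starting material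
3 | (E)-hex-2-enedial | O=C/C=C/CCC=O | intermediate
4 | but-3-yn-2-ol (one enantiomer; the SMILES omit the configuration of 4, 5 and 6) | CC(O)C#C | starting material
5 | but-3-yn-2-yl methanesulfonate | CC(OS(C)(=O)=O)C#C | intermediate
6 | tributyl(buta-1,2-dien-1-yl)stannane | [H]C([Sn](CCCC)(CCCC)CCCC)=C=C([H])C | intermediate
7 | (2E,6R,7R)-6-hydroxy-7-methylnon-2-en-8-ynal | O=C/C=C/CC[C@@H](O)[C@H](C)C#C | intermediate
8 | angelic acid, (Z)-2-methylbut-2-enoic acid | C/C=C(/C)C(=O)O | starting material
9 | angelic 2,4,6-trichlorobenzoic anhydride | C/C=C(/C)C(=O)OC(=O)c1c(Cl)cc(Cl)cc1Cl | intermediate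
10 | (2E,6R,7R)-6-angeloyloxy-7-methylnon-2-en-8-ynal | O=C/C=C/CC[C@@H](OC(=O)/C(C)=C\C)[C@H](C)C#C | intermediate
11 | 2-methylbut-3-en-1-ol (racemic) | C=CC(C)CO | starting material
12 | (2E,6R,7R,10E)-6-angeloyloxy-12-hydroxy-7,11-dimethyl-8-methylidenedodeca-2,10-dienal | O=C/C=C/CC[C@@H](OC(=O)/C(C)=C\C)[C@H](C)C(=C)C/C=C(\C)CO | intermediate
13 | (2E,6R,7R,10E)-6-angeloyloxy-7,11-dimethyl-8-methylidene-12-(pinacolatoboryl)dodeca-2,10-dienal | O=C/C=C/CC[C@@H](OC(=O)/C(C)=C\C)[C@H](C)C(=C)C/C=C(\C)CB1OC(C)(C)C(C)(C)O1 | intermediate
14 | ring A aldehyde: cyclohexane with C5 (CH3, allylboronate arm), C10 (CH2CHO), C4 CH3, C3 angelate | CC1(C)OB(C/C(C)=C/C[C@]2(C)[C@@H](C)[C@H](OC(=O)/C(C)=C\C)CC[C@H]2CC=O)OC1(C)C | intermediate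
15 | pinacol borate of 16 (C8–O–Bpin) | C=C(C)[C@@H]1C[C@]2(C)[C@@H](C)[C@H](OC(=O)/C(C)=C\C)CC[C@H]2C[C@H]1OB3OC(C)(C)C(C)(C)O3 | intermediate
16 | 3α-angeloyloxy-8β-hydroxy-10αH-eremophil-11-ene | C=C(C)[C@@H]1C[C@]2(C)[C@@H](C)[C@H](OC(=O)/C(C)=C\C)CC[C@H]2C[C@H]1O | intermediate
17 | 3α-angeloyloxy-10αH-eremophil-11-en-8-one | C=C(C)[C@@H]1C[C@]2(C)[C@@H](C)[C@H](OC(=O)/C(C)=C\C)CC[C@H]2CC1=O | intermediate
18 | 3α-angeloyloxy-8-trimethylsilyloxy-10αH-eremophila-8,11-diene | C=C(C)[C@@H]1C[C@]2(C)[C@@H](C)[C@H](OC(=O)/C(C)=C\C)CC[C@H]2C=C1O[Si](C)(C)C | intermediate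
19 | 3α-angeloyloxy-9α-trimethylsilyloxy-10αH-eremophil-11-en-8-one | C=C(C)[C@@H]1C[C@]2(C)[C@@H](C)[C@H](OC(=O)/C(C)=C\C)CC[C@H]2[C@H](O[Si](C)(C)C)C1=O | intermediate
20 | 3α-angeloyloxy-9α-hydroxy-10αH-eremophil-11-en-8-one | C=C(C)[C@@H]1C[C@]2(C)[C@@H](C)[C@H](OC(=O)/C(C)=C\C)CC[C@H]2[C@H](O)C1=O | intermediate
21 | (E)-3-methylpent-2-enoic acid | CC/C(C)=C/C(=O)O | starting material
22 | O-[(E)-3-methylpent-2-enoyl]-N,N'-dicyclohexylisourea | CC/C(C)=C/C(=O)OC(=NC1CCCCC1)NC1CCCCC1 | intermediate
23 | CNP0301161.1, (3R,4R,5R,7S,9S,10R) | C=C(C)[C@@H]1C[C@]2(C)[C@@H](C)[C@H](OC(=O)/C(C)=C\C)CC[C@H]2[C@H](OC(=O)/C=C(\C)CC)C1=O | target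

Total step count: 12. Longest linear sequence: 11 steps (4 → 5 → 6 → 7 → 10 → 12 → 13 → 16 → 17 → 18 → 20 → 23).

Steps most likely to fail

Step 8. Four things may go wrong:
- hydrogen atom transfer to the allylboronate alkene or to the newly formed isopropenyl group
- protodeboronation
- premature intermolecular allylboration
- poor facial selectivity at the planar C5 radical

The fallback separates the two bond formations with known chemistry. It sets out from 10 and comes back at 16. Compound 10 is coupled under the same ruthenium catalysis with 3-methylbut-1-ene to the prenyl trienal F1. The known iron-hydride reductive cyclisation (Fe(acac)3, PhSiH3, EtOH) gives the isolated monocyclic prenyl aldehyde F2, at which stage C5 epimers can be separated. A Me2AlCl-promoted carbonyl-ene reaction of the isopulegol type then closes ring B to 16.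

Step 7. The cationic palladium salt in methanol may acetalise the enal, and the product may be lost through allylboration of the aldehyde while it forms. The fallback sets out from 10 and comes back at 13. The Alder-ene coupling is run with 2-methylbut-3-en-1-yl acetate to give the allylic acetate F3. This is ionised under neutral conditions in a Miyaura-type borylation (B2pin2, Pd(dba)2, DMSO).

Step 10. The base may remove the more acidic allylic C7–H. That would cost regiocontrol and could lead to epimerisation or migration of the isopropenyl double bond into conjugation. The fallback uses no strong base; it sets out from 17 and 21 and comes back at 23.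
- Compound 21 is coupled with tert-butyl hydroxy(methyl)carbamate to the Boc-protected O-acylhydroxylamine F4.
- HCl in dioxane gives the N-methyl-O-acylhydroxylammonium chloride F5.
- F5 condenses with 17 at the less hindered C9 side and delivers the acyloxy group by [3,3]-sigmatropic rearrangement, giving the equatorial ester 23 directly.

Further compounds
F1 | step 8 | (2E,6R,7R)-6-angeloyloxy-7,11-dimethyl-8-methylidenedodeca-2,10-dienal | O=C/C=C/CC[C@@H](OC(=O)/C(C)=C\C)[C@H](C)C(=C)CC=C(C)C
F2 | step 8 | ring A aldehyde with prenyl arm on C5 | CC(C)=CC[C@]1(C)[C@@H](C)[C@H](OC(=O)/C(C)=C\C)CC[C@H]1CC=O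
F3 | step 7 | (2E,6R,7R,10E)-12-acetoxy-6-angeloyloxy-7,11-dimethyl-8-methylidenedodeca-2,10-dienal | O=C/C=C/CC[C@@H](OC(=O)/C(C)=C\C)[C@H](C)C(=C)C/C=C(\C)COC(C)=O
F4 | step 10 | tert-butyl methyl[(E)-3-methylpent-2-enoyloxy]carbamate | CC/C(C)=C/C(=O)ON(C)C(=O)OC(C)(C)C
F5 | step 10 | N-methyl-O-[(E)-3-methylpent-2-enoyl]hydroxylammonium chloride | CC/C(C)=C/C(=O)O[NH2+]C.[Cl-]
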